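**Retrosynthetic overview**
1. The target is a (2R)-chroman joined through CH2 to C6 of a cis-3a,7a-dimethyl-hexahydroinden-4-one. The last C–C disconnection is CH2–C6: Giese addition of iodide 10 to enone 23, then re-oxidation to the enone.
2. Pyran ring of the chroman: C2–C3 and O1–C8a are made in one flask from aryl enolsilane 4 and methyl pyruvate. A catalytic asymmetric Mukaiyama aldol sets C2, then fluoride-triggered SNAr closes the ring; the helper C4 carbonyl is reduced away and the ester carbon becomes the CH2I handle.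
3. Enabling feature: C2 of the pyran ring is a fully substituted carbinol carbon carrying CH3 and one exocyclic carbon, i.e. a latent pyruvate carbonyl. C4, the benzylic CH2 on C4a next to the O-bearing C8a, can be carried as an aryl ketone that supplies the C3 nucleophile and activates a C8a–F bond.
4. Hydrindenone: Cu-catalysed asymmetric conjugate addition to 3-methylcyclohexenone sets C7a; enolate methylation and 5-exo alkylation close the cyclopentane cis (C3a relayed); then α-methallylation, Mukaiyama hydration and Saegusa–Ito oxidation.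
5. Ring order: benzene and cyclohexanone rings bought; pyran ring (step 3); cyclopentane ring (step 10); ring enone (step 13, and again in step 15 after the halves are joined in step 14).

Key step: step 3

Remark: the given descriptors are read as 2R at the chroman carbon and cis (S,S) at the two methyl-bearing ring-fusion carbons; for both catalytic asymmetric steps (3 and 7) the ligand antipode that delivers this sense is used.

Step 1
Reactants: 1 4-fluoro-3-methylanisole
Product: 3 1-(2-fluoro-5-methoxy-3-methylphenyl)ethan-1-one, via aryllithium 2 (not isolated)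
Conditions: s-BuLi, PMDTA, THF, −78 °C; then MeC(O)N(OMe)Me, −78 → 0 °C; aq. NH4Cl
Reagents that add atoms: N-methoxy-N-methylacetamide, CC(=O)N(C)OC
Why: Directed ortho-lithiation with an amine-saturated alkyllithium should remove the most acidic ring proton, the one next to fluorine (the other fluorine-adjacent position carries the methyl group), and Weinreb-amide acylation stops at the ketone.

Step 2
Reactants: 3 1-(2-fluoro-5-methoxy-3-methylphenyl)ethan-1-one
Product: 4 {[1-(2-fluoro-5-methoxy-3-methylphenyl)ethenyl]oxy}trimethylsilane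
Conditions: Me3SiOTf, Et3N, CH2Cl2, 0 °C
Reagents that add atoms: trimethylsilyl trifluoromethanesulfonate, C[Si](C)(C)OS(=O)(=O)C(F)(F)F
Why: Soft enolisation (silyl triflate/amine) of a methyl ketone that can enolise in one direction only gives the enolsilane needed for the Mukaiyama aldol addition.

Step 3
Reactants: 4 {[1-(2-fluoro-5-methoxy-3-methylphenyl)ethenyl]oxy}trimethylsilane; 5 methyl pyruvate
Product: 7 methyl (2R)-6-methoxy-2,8-dimethyl-4-oxo-3,4-dihydro-2H-chromene-2-carboxylate, via silyl aldolate 6 (not isolated)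
Conditions: [Cu((R,R)-t-Bu-box)](OTf)2 (10 mol %), THF, −78 °C; then Bu4N[Ph3SiF2] (20 mol %), −78 → 0 °C
Reagents that add atoms: none
Why: Methyl pyruvate chelates the square-planar Cu(II)–bis(oxazoline) Lewis acid through its keto and ester oxygens, enolsilane 4 attacks the keto carbon (C2) from the face left open by the tert-butyl groups, and silyl transfer releases the tertiary silyl ether 6; fluoride then unmasks the tertiary alkoxide, which displaces the ortho-fluorine through a Meisenheimer adduct stabilised by the aryl ketone, and the fluoride set free carries the chain. The closest known reaction types are the Cu(II)–bis(oxazoline)-catalysed Mukaiyama aldol addition of ketone enolsilanes to pyruvate esters and the intramolecular SNAr of alkoxides on o-fluoroaryl ketones that gives chroman-4-ones. The pyranone ring closes by a 6-exo-trig addition–elimination at the aromatic carbon C8a. The only new stereocentre, C2, is set by the catalyst: the (R,R)-ligand should expose the Re face of the keto group (mirror image of the Si-face attack of the (S,S)-complex), and no later step touches this quaternary carbon. The step needs attack at the keto and not the ester carbonyl, which five-membered chelation secures, and a ring closure that outruns retro-aldol cleavage and base-induced re-opening of 7, for which the ortho-acyl activation of C–F (outweighing the para-methoxy group), the catalytic non-basic fluoride source and the low temperature are relied on.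

Step 4
Reactants: 7 methyl (2R)-6-methoxy-2,8-dimethyl-4-oxo-3,4-dihydro-2H-chromene-2-carboxylate
Product: 8 methyl (2R)-6-methoxy-2,8-dimethyl-3,4-dihydro-2H-chromene-2-carboxylate
Conditions: Et3SiH, CF3CO2H, 50 °C
Reagents that add atoms: none
Why: Ionic hydrogenation: the C4 carbonyl lies ortho to the ring oxygen, so the benzylic cation formed in acid should be trapped twice by the silane to give CH2, which also removes the only path (retro-oxa-Michael) by which C2 could racemise, while the α-aryloxy ester is inert.

Step 5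
Reactants: 8 methyl (2R)-6-methoxy-2,8-dimethyl-3,4-dihydro-2H-chromene-2-carboxylate
Product: 9 [(2R)-6-methoxy-2,8-dimethyl-3,4-dihydro-2H-chromen-2-yl]methanol
Conditions: LiAlH4, THF, 0 °C
Reagents that add atoms: none
Why: Hydride reduction of the ester to the primary alcohol; the quaternary C2 is not involved.

Step 6
Reactants: 9 [(2R)-6-methoxy-2,8-dimethyl-3,4-dihydro-2H-chromen-2-yl]methanol
Product: 10 (2R)-2-(iodomethyl)-6-methoxy-2,8-dimethyl-3,4-dihydro-2H-chromene
Conditions: I2, PPh3, imidazole, PhMe, 110 °C
Reagents that add atoms: iodine, II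
Why: Appel-type iodination (PPh3/I2/imidazole); the neopentyl-like primary carbon needs heat but can neither eliminate nor rearrange, and C2 keeps its configuration.

Step 7
Reactants: 11 3-methylcyclohex-2-en-1-one; 12 (3-bromopropoxy)(tert-butyl)dimethylsilane
Product: 15 (3R)-3-{3-[(tert-butyldimethylsilyl)oxy]propyl}-2,3-dimethylcyclohexan-1-one (both C2 epimers), via Grignard reagent 13 (not isolated), via magnesium enolate 14 (not isolated)
Conditions: 12, Mg, Et2O, 35 °C; then 11, Cu(OTf)2 (3 mol %), chiral C2-symmetric imidazolinium salt (NHC precursor, 4 mol %), Et2O, −30 °C; then MeI, DMPU, −30 → 23 °C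
Reagents that add atoms: iodomethane, CI
Why: Copper/NHC-catalysed asymmetric conjugate addition of a Grignard reagent to a β-substituted cyclohexenone creates the quaternary carbon under ligand control, and the regiospecific magnesium enolate is C-methylated between the carbonyl and the new centre; the configuration of that methyl-bearing carbon does not matter because it is enolised again in step 10.

Step 8
Reactants: 15 (3R)-3-{3-[(tert-butyldimethylsilyl)oxy]propyl}-2,3-dimethylcyclohexan-1-one (both C2 epimers)
Product: 16 (3R)-3-(3-hydroxypropyl)-2,3-dimethylcyclohexan-1-one (both C2 epimers)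
Conditions: HCl (1 %), MeOH, 23 °C
Reagents that add atoms: none
Why: Acid-catalysed methanolysis of the primary silyl ether; the hindered ketone should not ketalise.

Step 9
Reactants: 16 (3R)-3-(3-hydroxypropyl)-2,3-dimethylcyclohexan-1-one (both C2 epimers)
Product: 17 (3R)-3-(3-iodopropyl)-2,3-dimethylcyclohexan-1-one (both C2 epimers)
Conditions: I2, PPh3, imidazole, CH2Cl2, 0 → 23 °C
Reagents that add atoms: iodine, II
Why: Appel-type iodination of an unhindered primary alcohol; the ketone is untouched.

Step 10
Reactants: 17 (3R)-3-(3-iodopropyl)-2,3-dimethylcyclohexan-1-one (both C2 epimers)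
Product: 18 (3aS,7aS)-3a,7a-dimethyloctahydro-4H-inden-4-one
Conditions: t-BuOK, t-BuOH/THF, 23 °C
Reagents that add atoms: none
Why: Intramolecular enolate alkylation under equilibrating conditions: only the more substituted enolate can close a five-membered ring (5-exo-tet), and the three-carbon tether reaches only the enolate face on which it is anchored, so the second quaternary carbon (C3a) should form with the two methyl groups cis.

Step 11
Reactants: 18 (3aS,7aS)-3a,7a-dimethyloctahydro-4H-inden-4-one
Product: 20 (3aS,7aS)-3a,7a-dimethyl-5-(2-methylprop-2-en-1-yl)octahydro-4H-inden-4-one (both C5 epimers), via lithium enolate 19 (not isolated)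
Conditions: LDA, THF, −78 °C; then CH2=C(CH3)CH2Br, −78 → 0 °C
Reagents that add atoms: 3-bromo-2-methylprop-1-ene, CC(=C)CBr
Why: Enolate alkylation of a ketone that has α-hydrogens on one side only (C5), so the regiochemistry is fixed; the new stereocentre is erased in step 13.

Step 12
Reactants: 20 (3aS,7aS)-3a,7a-dimethyl-5-(2-methylprop-2-en-1-yl)octahydro-4H-inden-4-one (both C5 epimers)
Product: 21 (3aS,7aS)-5-(2-hydroxy-2-methylpropyl)-3a,7a-dimethyloctahydro-4H-inden-4-one (both C5 epimers)
Conditions: Co(acac)2 (20 mol %), PhSiH3, O2 (1 atm), i-PrOH, 23 °C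
Reagents that add atoms: dioxygen, O=O
Why: Mukaiyama hydration (cobalt-hydride hydrogen-atom transfer, trapping by O2) should give the Markovnikov tertiary alcohol from the 1,1-disubstituted alkene and leave the ketone alone.

Step 13
Reactants: 21 (3aS,7aS)-5-(2-hydroxy-2-methylpropyl)-3a,7a-dimethyloctahydro-4H-inden-4-one (both C5 epimers)
Product: 23 (3aS,7aS)-5-(2-hydroxy-2-methylpropyl)-3a,7a-dimethyl-1,2,3,3a,7,7a-hexahydro-4H-inden-4-one, via bis(trimethylsilyl) enol ether 22 (not isolated)
Conditions: Me3SiOTf, Et3N, CH2Cl2, 0 → 23 °C; then Pd(OAc)2, MeCN, 23 °C; 1 M HCl work-up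
Reagents that add atoms: none
Why: Saegusa–Ito oxidation: enolisation is possible toward C5 only, and β-hydride elimination from the palladium enolate into the ring should give the conjugated 5-substituted enone; the tertiary alcohol travels as its silyl ether and is freed on work-up.

Step 14
Reactants: 10 (2R)-2-(iodomethyl)-6-methoxy-2,8-dimethyl-3,4-dihydro-2H-chromene; 23 (3aS,7aS)-5-(2-hydroxy-2-methylpropyl)-3a,7a-dimethyl-1,2,3,3a,7,7a-hexahydro-4H-inden-4-one
Product: 24 (3aS,7aS)-5-(2-hydroxy-2-methylpropyl)-6-{[(2R)-6-methoxy-2,8-dimethyl-3,4-dihydro-2H-chromen-2-yl]methyl}-3a,7a-dimethyloctahydro-4H-inden-4-one (epimers at C5 and C6)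
Conditions: (Me3Si)3SiH, Et3B/air, PhMe, 0 °C, 10 in excess
Reagents that add atoms: none
Why: Giese reaction: iodine abstraction by the silyl radical gives the nucleophilic primary chroman-2-ylmethyl radical, which should add to the β-carbon (C6) of the enone; the two new ring stereocentres need no control because both become sp2 in step 15, and the radical centre is insulated from C2.

Step 15
Reactants: 24 (3aS,7aS)-5-(2-hydroxy-2-methylpropyl)-6-{[(2R)-6-methoxy-2,8-dimethyl-3,4-dihydro-2H-chromen-2-yl]methyl}-3a,7a-dimethyloctahydro-4H-inden-4-one (epimers at C5 and C6)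
Product: 26 (3aS,7aS)-5-(2-hydroxy-2-methylpropyl)-6-{[(2R)-6-methoxy-2,8-dimethyl-3,4-dihydro-2H-chromen-2-yl]methyl}-3a,7a-dimethyl-1,2,3,3a,7,7a-hexahydro-4H-inden-4-one, via bis(trimethylsilyl) enol ether 25 (not isolated)
Conditions: Me3SiOTf, Et3N, CH2Cl2, 0 → 23 °C; then Pd(OAc)2, MeCN, 23 °C; 1 M HCl work-up
Reagents that add atoms: none
Why: Second Saegusa–Ito oxidation: the ketone again enolises toward C5 only, palladium should add anti to the C6 substituent and so syn to the C6 hydrogen, and β-hydride elimination restores the tetrasubstituted enone under non-basic conditions, which avoids base-induced opening of the chroman through the γ-CH2.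

**Compound list**
1 | 4-fluoro-3-methylanisole | COc1ccc(F)c(C)c1 | starting material
2 | (2-fluoro-5-methoxy-3-methylphenyl)lithium | [Li]c1cc(OC)cc(C)c1F | intermediate
3 | 1-(2-fluoro-5-methoxy-3-methylphenyl)ethan-1-one | CC(=O)c1cc(OC)cc(C)c1F | intermediate
4 | {[1-(2-fluoro-5-methoxy-3-methylphenyl)ethenyl]oxy}trimethylsilane | C=C(O[Si](C)(C)C)c1cc(OC)cc(C)c1F | intermediate
5 | methyl pyruvate | CC(=O)C(=O)OC | starting material
6 | methyl (2R)-4-(2-fluoro-5-methoxy-3-methylphenyl)-2-methyl-4-oxo-2-[(trimethylsilyl)oxy]butanoate | COC(=O)[C@@](C)(CC(=O)c1cc(OC)cc(C)c1F)O[Si](C)(C)C | intermediate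
7 | methyl (2R)-6-methoxy-2,8-dimethyl-4-oxo-3,4-dihydro-2H-chromene-2-carboxylate | COc1cc(C)c2c(c1)C(=O)C[C@](C)(C(=O)OC)O2 | intermediate
8 | methyl (2R)-6-methoxy-2,8-dimethyl-3,4-dihydro-2H-chromene-2-carboxylate | COc1cc(C)c2c(c1)CC[C@](C)(C(=O)OC)O2 | intermediate
9 | [(2R)-6-methoxy-2,8-dimethyl-3,4-dihydro-2H-chromen-2-yl]methanol | COc1cc(C)c2c(c1)CC[C@](C)(CO)O2 | intermediate
10 | (2R)-2-(iodomethyl)-6-methoxy-2,8-dimethyl-3,4-dihydro-2H-chromene | COc1cc(C)c2c(c1)CC[C@](C)(CI)O2 | intermediate
11 | 3-methylcyclohex-2-en-1-one | CC1=CC(=O)CCC1 | starting material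
12 | (3-bromopropoxy)(tert-butyl)dimethylsilane | CC(C)(C)[Si](C)(C)OCCCBr | starting material
13 | {3-[(tert-butyldimethylsilyl)oxy]propyl}magnesium bromide | CC(C)(C)[Si](C)(C)OCCC[Mg]Br | intermediate
14 | bromomagnesium (3R)-3-{3-[(tert-butyldimethylsilyl)oxy]propyl}-3-methylcyclohex-1-en-1-olate | CC(C)(C)[Si](C)(C)OCCC[C@@]1(C)CCCC(O[Mg]Br)=C1 | intermediate
15 | (3R)-3-{3-[(tert-butyldimethylsilyl)oxy]propyl}-2,3-dimethylcyclohexan-1-one (both C2 epimers) | CC(C)(C)[Si](C)(C)OCCC[C@@]1(C)CCCC(=O)C1C | intermediate
16 | (3R)-3-(3-hydroxypropyl)-2,3-dimethylcyclohexan-1-one (both C2 epimers) | OCCC[C@@]1(C)CCCC(=O)C1C | intermediate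
17 | (3R)-3-(3-iodopropyl)-2,3-dimethylcyclohexan-1-one (both C2 epimers) | ICCC[C@@]1(C)CCCC(=O)C1C | intermediate
18 | (3aS,7aS)-3a,7a-dimethyloctahydro-4H-inden-4-one (cis ring fusion) | C1CC(=O)[C@@]2(C)CCC[C@@]2(C)C1 | intermediate
19 | lithium (3aS,7aS)-3a,7a-dimethyl-2,3,3a,6,7,7a-hexahydro-1H-inden-4-olate | C1C=C(O[Li])[C@@]2(C)CCC[C@@]2(C)C1 | intermediate
20 | (3aS,7aS)-3a,7a-dimethyl-5-(2-methylprop-2-en-1-yl)octahydro-4H-inden-4-one (both C5 epimers) | C1C(CC(C)=C)C(=O)[C@@]2(C)CCC[C@@]2(C)C1 | intermediate
21 | (3aS,7aS)-5-(2-hydroxy-2-methylpropyl)-3a,7a-dimethyloctahydro-4H-inden-4-one (both C5 epimers) | C1C(CC(C)(C)O)C(=O)[C@@]2(C)CCC[C@@]2(C)C1 | intermediate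
22 | trimethylsilyl enol ether of 21 with the tertiary alcohol as its trimethylsilyl ether | C1C(CC(C)(C)O[Si](C)(C)C)=C(O[Si](C)(C)C)[C@@]2(C)CCC[C@@]2(C)C1 | intermediate
23 | (3aS,7aS)-5-(2-hydroxy-2-methylpropyl)-3a,7a-dimethyl-1,2,3,3a,7,7a-hexahydro-4H-inden-4-one | C1=C(CC(C)(C)O)C(=O)[C@@]2(C)CCC[C@@]2(C)C1 | intermediate
24 | (3aS,7aS)-5-(2-hydroxy-2-methylpropyl)-6-{[(2R)-6-methoxy-2,8-dimethyl-3,4-dihydro-2H-chromen-2-yl]methyl}-3a,7a-dimethyloctahydro-4H-inden-4-one (epimers at C5 and C6) | COc1cc(C)c2c(c1)CC[C@](C)(CC1C(CC(C)(C)O)C(=O)[C@@]3(C)CCC[C@@]3(C)C1)O2 | intermediate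
25 | trimethylsilyl enol ether of 24 with the tertiary alcohol as its trimethylsilyl ether | COc1cc(C)c2c(c1)CC[C@](C)(CC1C(CC(C)(C)O[Si](C)(C)C)=C(O[Si](C)(C)C)[C@@]3(C)CCC[C@@]3(C)C1)O2 | intermediate
26 | (3aS,7aS)-5-(2-hydroxy-2-methylpropyl)-6-{[(2R)-6-methoxy-2,8-dimethyl-3,4-dihydro-2H-chromen-2-yl]methyl}-3a,7a-dimethyl-1,2,3,3a,7,7a-hexahydro-4H-inden-4-one (CNP0224132.1) | COc1cc(C)c2c(c1)CC[C@](C)(CC1=C(CC(C)(C)O)C(=O)[C@@]3(C)CCC[C@@]3(C)C1)O2 | target

**Totals**
Total step count: 15. Longest linear sequence: 9 steps (steps 7 to 15); the chroman branch is 8 steps (1 to 6, 14, 15).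

**Steps most likely to fail**

Step 3. What may go wrong: retro-aldol cleavage of the desilylated aldolate before ring closure and reversible base-induced opening of the pyranone, both eroding the enantiomeric purity, together with slow displacement of a fluoride that is para to methoxy. The fallback sets out from ketone 3 and returns to the route at ester 8. Hydroxide displaces the activated fluorine of 3 (KOH, DMSO/H2O, 80 °C) to give 1-(2-hydroxy-5-methoxy-3-methylphenyl)ethan-1-one F1. Kabbe condensation of F1 with methyl pyruvate 5 (pyrrolidine, MeOH, 60 °C; aldol condensation, then oxa-Michael closure, so that the ring now closes at O1–C2) gives racemic methyl 6-methoxy-2,8-dimethyl-4-oxo-3,4-dihydro-2H-chromene-2-carboxylate F2. Ionic hydrogenation as in step 4 gives racemic methyl 6-methoxy-2,8-dimethyl-3,4-dihydro-2H-chromene-2-carboxylate F3, and chromatography of F3 on a chiral stationary phase delivers 8.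

Step 14. What may go wrong: fragmentation of the β-aryloxyalkyl radical (opening of the pyran ring) and hydrogen-atom transfer to the radical before it adds to the hindered β-carbon. The fallback is a polar olefination that sets out from alcohol 9 and enone 23 and returns at target 26. Swern oxidation of 9 gives the non-enolisable (2R)-6-methoxy-2,8-dimethyl-3,4-dihydro-2H-chromene-2-carbaldehyde F4. Phosphoniosilylation of 23 (PPh3, Et3SiOTf, 2,6-lutidine, THF) gives the β-phosphonio silyl enol ether triflate, with the tertiary alcohol also silylated, F5. Deprotonation of F5 with n-BuLi at −78 °C and Wittig reaction of the ylide with F4 gives the silyl dienol ether F6. HF·pyridine removes both silyl groups to give the β,γ-unsaturated ketone F7, which is brought into conjugation with a trace of acid (PPTS) or RhCl3 to give 26.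

Step 7. What may go wrong: incomplete facial discrimination with the functionalised Grignard reagent, competing 1,2-addition, and proton exchange during C-methylation of the magnesium enolate (regioisomeric or double methylation). The fallback exchanges the roles of the two β-substituents; it sets out from Grignard reagent 13 and returns at ketone 15. Addition of 13 to 3-ethoxycyclohex-2-en-1-one and dilute-acid work-up (Stork–Danheiser) gives 3-{3-[(tert-butyldimethylsilyl)oxy]propyl}cyclohex-2-en-1-one F8. Copper/phosphoramidite-catalysed asymmetric conjugate addition of Me3Al, with trapping of the aluminium enolate by Me3SiOTf, gives {[(3R)-3-{3-[(tert-butyldimethylsilyl)oxy]propyl}-3-methylcyclohex-1-en-1-yl]oxy}trimethylsilane F9. MeLi regenerates the enolate regiospecifically and MeI gives 15.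

**Further compounds**
F1 | step 3 | 1-(2-hydroxy-5-methoxy-3-methylphenyl)ethan-1-one | CC(=O)c1cc(OC)cc(C)c1O
F2 | step 3 | methyl 6-methoxy-2,8-dimethyl-4-oxo-3,4-dihydro-2H-chromene-2-carboxylate (racemic) | COc1cc(C)c2c(c1)C(=O)CC(C)(C(=O)OC)O2
F3 | step 3 | methyl 6-methoxy-2,8-dimethyl-3,4-dihydro-2H-chromene-2-carboxylate (racemic) | COc1cc(C)c2c(c1)CCC(C)(C(=O)OC)O2
F4 | step 14 | (2R)-6-methoxy-2,8-dimethyl-3,4-dihydro-2H-chromene-2-carbaldehyde | COc1cc(C)c2c(c1)CC[C@](C)(C=O)O2
F5 | step 14 | [(3aS,7aS)-3a,7a-dimethyl-6-{2-methyl-2-[(triethylsilyl)oxy]propyl}-7-[(triethylsilyl)oxy]-2,3,3a,4,5,7a-hexahydro-1H-inden-5-yl]triphenylphosphonium trifluoromethanesulfonate | CC[Si](CC)(CC)OC(C)(C)CC1=C(O[Si](CC)(CC)CC)[C@@]2(C)CCC[C@@]2(C)CC1[P+](c1ccccc1)(c1ccccc1)c1ccccc1.[O-]S(=O)(=O)C(F)(F)F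
F6 | step 14 | silyl dienol ether from the Wittig reaction of the ylide of F5 with F4 (6-alkylidene, E/Z not fixed, both oxygens as triethylsilyl ethers) | COc1cc(C)c2c(c1)CC[C@](C)(C=C1C(CC(C)(C)O[Si](CC)(CC)CC)=C(O[Si](CC)(CC)CC)[C@@]3(C)CCC[C@@]3(C)C1)O2
F7 | step 14 | (3aS,7aS)-5-(2-hydroxy-2-methylpropyl)-6-{[(2R)-6-methoxy-2,8-dimethyl-3,4-dihydro-2H-chromen-2-yl]methylidene}-3a,7a-dimethyloctahydro-4H-inden-4-one (C5 epimers, E/Z not fixed) | COc1cc(C)c2c(c1)CC[C@](C)(C=C1C(CC(C)(C)O)C(=O)[C@@]3(C)CCC[C@@]3(C)C1)O2
F8 | step 7 | 3-{3-[(tert-butyldimethylsilyl)oxy]propyl}cyclohex-2-en-1-one | CC(C)(C)[Si](C)(C)OCCCC1=CC(=O)CCC1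
F9 | step 7 | {[(3R)-3-{3-[(tert-butyldimethylsilyl)oxy]propyl}-3-methylcyclohex-1-en-1-yl]oxy}trimethylsilane | CC(C)(C)[Si](C)(C)OCCC[C@@]1(C)CCCC(O[Si](C)(C)C)=C1
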